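**Plan**

1. Locants: tetralin C1–C4, C4a, C8a (C1 diarylmethine, C4 benzylic CH2); oxolane O1′, C2′–C5′ (C2′ aryl, C3′ CH2OH, C4′ OH and benzyl). Late cuts: the four phenol O–benzyl bonds, then the oxolane O1′–C2′ bond (benzylic ether), then the acyclic C2′–C3′ bond (aldol of a biaryl aldehyde with a malic-acid-derived acyl unit carrying C3′–C5′).
2. Central cut: tetralin C2–C3. C2 and C3 each bear a CH2OH group, so both are α-carbons of latent esters; C3 also bears oxygen; C1 and C4 carry no acidifying group. A bis-enolate of the seco-diester can therefore be oxidised so that C2 and C3 join and the six-membered ring closes.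
3. Earlier cuts: C1–aryl (rhodium-catalysed 1,4-arylation of a cinnamate), the biaryl bond (Suzuki–Miyaura), the cinnamate C=C (Mizoroki–Heck) and C4–aryl (Grignard opening of a glycidic ester).
4. Forward: biaryl boronic acid (steps 1–7) and cinnamate (steps 8–12) are joined at C1 (step 13); the tetralin ring closes (step 14); the oxolane chain is attached by an Evans aldol (step 20) and reduced; the oxolane ring closes (step 22); hydrogenolysis ends the route.
5. Stereochemistry: C1 from the chiral diene–rhodium catalyst; C2 and C3 from C1 in the ring closure; C4′ from (S)-malic acid (alkylation with self-regeneration of the stereocentre); C3′ from the (S)-oxazolidinone auxiliary; C2′ trans to C3′ in the ether closure.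

Key step: step 14

Assumption: the 2R configuration of the lactate-derived carbon in 13–17 is arbitrary, because this carbon becomes an enolate carbon in step 14; the biaryl axis (two ortho substituents) is taken as freely rotating.

**Route**

Step 1
Reactants: 1 5-bromovanillin
Product: 2 4-(benzyloxy)-3-bromo-5-methoxybenzaldehyde
Conditions: BnBr, K2CO3, DMF, 60 °C
Reagents that add atoms: benzyl bromide, BrCc1ccccc1
Why: Williamson ether synthesis on the acidic phenol gives a benzyl ether that should survive every base, organometallic and hydride step that follows.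

Step 2
Reactants: 2 4-(benzyloxy)-3-bromo-5-methoxybenzaldehyde
Product: 3 2-[4-(benzyloxy)-3-bromo-5-methoxyphenyl]-1,3-dioxolane
Conditions: ethylene glycol, p-TsOH (cat.), toluene, reflux, Dean–Stark
Reagents that add atoms: ethylene glycol, OCCO
Why: Acid-catalysed acetalisation with azeotropic removal of water masks the aldehyde against the aryllithium and enolate chemistry ahead.

Step 3
Reactants: 3 2-[4-(benzyloxy)-3-bromo-5-methoxyphenyl]-1,3-dioxolane
Product: 4 2-[4-(benzyloxy)-3-methoxy-5-(4,4,5,5-tetramethyl-1,3,2-dioxaborolan-2-yl)phenyl]-1,3-dioxolane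
Conditions: B2pin2, PdCl2(dppf) (3 mol %), KOAc, dioxane, 90 °C
Reagents that add atoms: bis(pinacolato)diboron, CC1(C)OB(OC1(C)C)B1OC(C)(C)C(C)(C)O1
Why: Miyaura borylation of the aryl bromide tolerates the acetal and the ortho benzyloxy group and should give the boronate for the biaryl coupling.

Step 4
Reactants: 5 4-bromo-2-methoxyphenol
Product: 6 4-bromo-2-iodo-6-methoxyphenol
Conditions: NIS, p-TsOH (cat.), MeCN, 0 °C to rt
Reagents that add atoms: N-iodosuccinimide, O=C1CCC(=O)N1I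
Why: Electrophilic aromatic iodination should go to the only free position ortho to the phenol, the para position being blocked by bromine.

Step 5
Reactants: 6 4-bromo-2-iodo-6-methoxyphenol
Product: 7 2-(benzyloxy)-5-bromo-1-iodo-3-methoxybenzene
Conditions: BnBr, K2CO3, DMF, 60 °C
Reagents that add atoms: benzyl bromide, BrCc1ccccc1
Why: Williamson ether synthesis protects the flanked phenol as its benzyl ether.

Step 6
Reactants: 4 the pinacol boronate; 7 2-(benzyloxy)-5-bromo-1-iodo-3-methoxybenzene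
Product: 8 2-[2',6-bis(benzyloxy)-5'-bromo-3',5-dimethoxy-[1,1'-biphenyl]-3-yl]-1,3-dioxolane
Conditions: Pd(PPh3)4 (5 mol %), K2CO3, dioxane–H2O, 80 °C
Reagents that add atoms: none
Why: Suzuki–Miyaura coupling should occur only at the C–I bond, whose oxidative addition is much faster than that of the C–Br bond, so the bromide para to the benzyloxy group is kept.

Step 7
Reactants: 8 the bromobiaryl acetal
Product: 10 [2',6-bis(benzyloxy)-5'-(1,3-dioxolan-2-yl)-3',5-dimethoxy-[1,1'-biphenyl]-3-yl]boronic acid, via aryllithium 9 (not isolated)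
Conditions: n-BuLi, THF, −78 °C; B(OiPr)3, −78 °C to rt; H2O
Reagents that add atoms: triisopropyl borate, CC(C)OB(OC(C)C)OC(C)C; water, O
Why: Bromine–lithium exchange followed by borylation and hydrolysis of the borate is a standard route to aryl boronic acids, and acetal and benzyl ethers are inert to n-BuLi at −78 °C.

Step 8
Reactants: 5 4-bromo-2-methoxyphenol
Product: 11 1-(benzyloxy)-4-bromo-2-methoxybenzene
Conditions: BnBr, K2CO3, DMF, 60 °C
Reagents that add atoms: benzyl bromide, BrCc1ccccc1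
Why: Williamson ether synthesis protects the phenol before Grignard formation.

Step 9
Reactants: 11 1-(benzyloxy)-4-bromo-2-methoxybenzene
Product: 13 methyl (2R)-3-[4-(benzyloxy)-3-methoxyphenyl]-2-hydroxypropanoate, via aryl Grignard reagent 12 (not isolated)
Conditions: Mg, THF, reflux; then CuI (10 mol %), methyl (R)-glycidate, THF, −40 °C; H2O
Reagents that add atoms: methyl (2R)-oxirane-2-carboxylate, COC(=O)[C@H]1CO1
Why: Copper-catalysed opening of a glycidic ester by an aryl Grignard reagent takes place at the terminal epoxide carbon and leaves the C2 configuration and, at low temperature, the ester untouched.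

Step 10
Reactants: 13 methyl (2R)-3-[4-(benzyloxy)-3-methoxyphenyl]-2-hydroxypropanoate
Product: 14 methyl (2R)-3-[4-(benzyloxy)-3-methoxyphenyl]-2-(methoxymethoxy)propanoate
Conditions: MOMCl, iPr2NEt, CH2Cl2, 0 °C to rt
Reagents that add atoms: chloromethyl methyl ether, COCCl
Why: O-alkylation gives a methoxymethyl ether that tolerates LDA and copper dibromide and can be removed by acid before the aldol step.

Step 11
Reactants: 14 the methoxymethyl-protected aryl-lactate
Product: 15 methyl (2R)-3-[4-(benzyloxy)-2-bromo-5-methoxyphenyl]-2-(methoxymethoxy)propanoate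
Conditions: NBS, MeCN, 0 °C
Reagents that add atoms: N-bromosuccinimide, O=C1CCC(=O)N1Br
Why: Electrophilic aromatic bromination should go para to the methoxy group and ortho to the side chain, the most activated free position of a 4-alkyl-1,2-dialkoxybenzene.

Step 12
Reactants: 15 the aryl bromide
Product: 16 methyl (2E)-3-{5-(benzyloxy)-4-methoxy-2-[(2R)-3-methoxy-2-(methoxymethoxy)-3-oxopropyl]phenyl}prop-2-enoate
Conditions: methyl acrylate, Pd(OAc)2 (5 mol %), P(o-tol)3, Et3N, DMF, 100 °C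
Reagents that add atoms: methyl acrylate, C=CC(=O)OC
Why: Mizoroki–Heck coupling of the aryl bromide with the acrylate gives the E-cinnamate by syn insertion and syn β-hydride elimination.

Step 13
Reactants: 16 the cinnamate; 10 the biaryl boronic acid
Product: 17 methyl (3S)-3-[2',6-bis(benzyloxy)-5'-(1,3-dioxolan-2-yl)-3',5-dimethoxy-[1,1'-biphenyl]-3-yl]-3-{5-(benzyloxy)-4-methoxy-2-[(2R)-3-methoxy-2-(methoxymethoxy)-3-oxopropyl]phenyl}propanoate
Conditions: [RhCl(C2H4)2]2 (2.5 mol %), (R,R)-2,5-diphenylbicyclo[2.2.2]octa-2,5-diene (5.5 mol %), KOH (0.2 equiv), dioxane–H2O 10:1, 50 °C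
Reagents that add atoms: none
Why: Hayashi–Miyaura asymmetric 1,4-addition transfers the aryl group from rhodium to the β-carbon of the cinnamate, and the chiral diene should direct it to the Re face to set C1 as S (the sense is inferred from enone additions with this ligand class, and the antipodal ligand is available if this substrate reverses it).

Step 14
Reactants: 17 the seco-diester
Product: 19 dimethyl (1S,2R,3S)-7-(benzyloxy)-1-[2',6-bis(benzyloxy)-5'-(1,3-dioxolan-2-yl)-3',5-dimethoxy-[1,1'-biphenyl]-3-yl]-6-methoxy-3-(methoxymethoxy)-1,2,3,4-tetrahydronaphthalene-2,3-dicarboxylate, via dilithium bis-enolate 18 (not isolated)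
Conditions: LDA (2.3 equiv), THF (0.01 M), −78 °C; then CuBr2 (2.5 equiv), −78 to 0 °C
Reagents that add atoms: none
Why: Proposed new method: two equivalents of LDA convert both ester α-positions (C2–H2 and the oxygenated C3–H) into the dilithium bis-enolate 18, and one-electron oxidation by CuBr2 turns the more electron-rich α-alkoxy enolate into a captodatively stabilised C3 radical (or its copper-bound equivalent) that is trapped by the enolate carbon C2, a second oxidation then giving the diester. The closest known reactions are the intramolecular oxidative coupling of diester dienolates to trans-cycloalkane-1,2-dicarboxylates and oxidative enolate heterocouplings, but an α-alkoxy ester enolate that ends as a fully substituted carbinol carbon has not been used as a partner. The six-membered ring closes by 6-exo-trig attack of C3 on the exocyclic enolate double bond at C2, the two α-carbons being held 1,6 to each other by the ortho-disubstituted arene. C2 is set in a chair-like transition state in which the C1 aryl group and the C2 ester unit are both equatorial (trans), and this arrangement could be restored by methoxide equilibration because C2–H is the only acidic C–H left in 19. C3 is set by the same chair, since the known trans preference of these couplings places the second ester unit equatorial as well, hence cis to the C1 aryl group, and leaves the small methoxymethoxy group axial. The step needs ring closure to outrun intermolecular coupling and α-bromination and needs C1 to direct the face at C3, which high dilution, the absence of any β-leaving group and the equatorial preference of the large C1 biaryl group should secure.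

Step 15
Reactants: 19 the tetralin diester acetal
Product: 20 dimethyl (1S,2R,3S)-7-(benzyloxy)-1-[2',6-bis(benzyloxy)-5'-formyl-3',5-dimethoxy-[1,1'-biphenyl]-3-yl]-3-hydroxy-6-methoxy-1,2,3,4-tetrahydronaphthalene-2,3-dicarboxylate
Conditions: 3 M HCl, THF–MeOH, 50 °C
Reagents that add atoms: water, O
Why: Acid hydrolysis should cleave the dioxolane and the methoxymethyl ether in one operation, while aryl benzyl ethers and methyl esters are stable to these conditions.

Step 16
Reactants: 21 (S)-malic acid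
Product: 22 [(2S,4S)-2-tert-butyl-5-oxo-1,3-dioxolan-4-yl]acetic acid
Conditions: pivalaldehyde, p-TsOH (cat.), H2SO4 (cat.), pentane, reflux, Dean–Stark
Reagents that add atoms: pivalaldehyde, CC(C)(C)C=O
Why: Acetalisation of the α-hydroxy acid unit gives the dioxolanone and leaves the β-carboxyl free, and the acetal carbon is set cis to the side chain under thermodynamic control.

Step 17
Reactants: 23 [3-(benzyloxy)-4-methoxyphenyl]methanol
Product: 24 2-(benzyloxy)-4-(bromomethyl)-1-methoxybenzene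
Conditions: PBr3, Et2O, 0 °C
Reagents that add atoms: phosphorus tribromide, BrP(Br)Br
Why: Conversion of the benzylic alcohol into the bromide by PBr3 is a standard substitution, and the product is used at once.

Step 18
Reactants: 22 the dioxolanone acid; 24 the benzylic bromide
Product: 26 {(2S,4S)-4-[3-(benzyloxy)-4-methoxybenzyl]-2-tert-butyl-5-oxo-1,3-dioxolan-4-yl}acetic acid, via dilithium dianion 25 (not isolated)
Conditions: LiHMDS (2.2 equiv), THF, −78 °C; then 24, −78 to −20 °C; 1 M HCl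
Reagents that add atoms: none
Why: Enolate alkylation with self-regeneration of the stereocentre: the benzylic bromide enters the dioxolanone enolate trans to the tert-butyl group, so the fully substituted carbinol carbon (the later C4′) forms with overall retention.

Step 19
Reactants: 26 the alkylated dioxolanone acid
Product: 28 (4S)-4-benzyl-3-({(2S,4S)-4-[3-(benzyloxy)-4-methoxybenzyl]-2-tert-butyl-5-oxo-1,3-dioxolan-4-yl}acetyl)-1,3-oxazolidin-2-one, via mixed pivalic anhydride 27 (not isolated)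
Conditions: PivCl, Et3N, THF, −20 °C; then (S)-4-benzyl-1,3-oxazolidin-2-one, LiCl, rt
Reagents that add atoms: (4S)-4-benzyl-1,3-oxazolidin-2-one, O=C1N[C@@H](Cc2ccccc2)CO1
Why: N-acylation of the oxazolidinone through the mixed anhydride under LiCl and amine conditions is mild enough to spare the hindered dioxolanone.

Step 20
Reactants: 28 the acyl oxazolidinone; 20 the biaryl aldehyde
Product: 30 dimethyl (1S,2R,3S)-1-{5'-[(1S,2R)-3-[(4S)-4-benzyl-2-oxo-1,3-oxazolidin-3-yl]-2-{(2S,4S)-4-[3-(benzyloxy)-4-methoxybenzyl]-2-tert-butyl-5-oxo-1,3-dioxolan-4-yl}-1-hydroxy-3-oxopropyl]-2',6-bis(benzyloxy)-3',5-dimethoxy-[1,1'-biphenyl]-3-yl}-7-(benzyloxy)-3-hydroxy-6-methoxy-1,2,3,4-tetrahydronaphthalene-2,3-dicarboxylate, via dibutylboron Z-enolate 29 (not isolated)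
Conditions: 28 (1.5 equiv), Bu2BOTf, iPr2NEt, CH2Cl2, 0 °C; then 20, −78 to 0 °C; pH 7 buffer, MeOH, H2O2
Reagents that add atoms: none
Why: Evans syn-aldol addition through a Zimmerman–Traxler transition state, in which the benzyl group of the auxiliary shields one enolate face, sets C3′ (R in the final locants) and the syn carbinol centre C2′.

Step 21
Reactants: 30 the aldol adduct
Product: 31 (1S,2S,3S)-7-(benzyloxy)-1-{2',6-bis(benzyloxy)-5'-[(1S,2R,3S)-3-[3-(benzyloxy)-4-methoxybenzyl]-1,3,4-trihydroxy-2-(hydroxymethyl)butyl]-3',5-dimethoxy-[1,1'-biphenyl]-3-yl}-2,3-bis(hydroxymethyl)-6-methoxy-1,2,3,4-tetrahydronaphthalen-3-ol (tetralin locants as in the plan)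
Conditions: LiBH4 (excess), MeOH, THF, 0 to 40 °C
Reagents that add atoms: none
Why: Borohydride reduction should cleave the acyl oxazolidinone to the primary alcohol, reduce both methyl esters and open the dioxolanone to the 1,2-diol in one operation without touching any stereocentre.

Step 22
Reactants: 31 the heptaol
Product: 32 (1S,2S,3S)-7-(benzyloxy)-1-{2',6-bis(benzyloxy)-5'-[(2S,3R,4S)-4-[3-(benzyloxy)-4-methoxybenzyl]-4-hydroxy-3-(hydroxymethyl)oxolan-2-yl]-3',5-dimethoxy-[1,1'-biphenyl]-3-yl}-2,3-bis(hydroxymethyl)-6-methoxy-1,2,3,4-tetrahydronaphthalen-3-ol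
Conditions: CSA (0.1 equiv), CH2Cl2–THF, 0 °C
Reagents that add atoms: none
Why: Acid-mediated SN1 cycloetherification: the benzylic cation stabilised by the para benzyloxy group is captured by the C5′ hydroxyl, the only one that gives a five-membered ring, and closure trans to the C3′ substituent should set C2′ as S.

Step 23
Reactants: 32 the tetrabenzyl ether
Product: 33 CNP0252244.1, (1S,2S,3S)-1-{2',6-dihydroxy-5'-[(2S,3R,4S)-4-hydroxy-4-(3-hydroxy-4-methoxybenzyl)-3-(hydroxymethyl)oxolan-2-yl]-3',5-dimethoxy-[1,1'-biphenyl]-3-yl}-2,3-bis(hydroxymethyl)-6-methoxy-1,2,3,4-tetrahydronaphthalene-3,7-diol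
Conditions: H2 (1 atm), Pd/C (10 %), EtOAc–MeOH, rt
Reagents that add atoms: none
Why: Catalytic hydrogenolysis cleaves the four aryl benzyl ethers much faster than the benzylic C–O bond of the 2-aryl-oxolane, so the reaction is stopped once hydrogen uptake for four benzyl groups is complete.

**Compound list**

1 | 5-bromovanillin | COc1cc(C=O)cc(Br)c1O | starting material
2 | 4-(benzyloxy)-3-bromo-5-methoxybenzaldehyde | COc1cc(C=O)cc(Br)c1OCc1ccccc1 | intermediate
3 | 2-[4-(benzyloxy)-3-bromo-5-methoxyphenyl]-1,3-dioxolane | COc1cc(C2OCCO2)cc(Br)c1OCc1ccccc1 | intermediate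
4 | 2-[4-(benzyloxy)-3-methoxy-5-(4,4,5,5-tetramethyl-1,3,2-dioxaborolan-2-yl)phenyl]-1,3-dioxolane | COc1cc(C2OCCO2)cc(B2OC(C)(C)C(C)(C)O2)c1OCc1ccccc1 | intermediate
5 | 4-bromo-2-methoxyphenol | COc1cc(Br)ccc1O | starting material
6 | 4-bromo-2-iodo-6-methoxyphenol | COc1cc(Br)cc(I)c1O | intermediate
7 | 2-(benzyloxy)-5-bromo-1-iodo-3-methoxybenzene | COc1cc(Br)cc(I)c1OCc1ccccc1 | intermediate
8 | 2-[2',6-bis(benzyloxy)-5'-bromo-3',5-dimethoxy-[1,1'-biphenyl]-3-yl]-1,3-dioxolane | COc1cc(C2OCCO2)cc(-c2cc(Br)cc(OC)c2OCc2ccccc2)c1OCc1ccccc1 | intermediate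
9 | [2',6-bis(benzyloxy)-5'-(1,3-dioxolan-2-yl)-3',5-dimethoxy-[1,1'-biphenyl]-3-yl]lithium | COc1cc(C2OCCO2)cc(-c2cc([Li])cc(OC)c2OCc2ccccc2)c1OCc1ccccc1 | intermediate
10 | [2',6-bis(benzyloxy)-5'-(1,3-dioxolan-2-yl)-3',5-dimethoxy-[1,1'-biphenyl]-3-yl]boronic acid | COc1cc(C2OCCO2)cc(-c2cc(B(O)O)cc(OC)c2OCc2ccccc2)c1OCc1ccccc1 | intermediate
11 | 1-(benzyloxy)-4-bromo-2-methoxybenzene | COc1cc(Br)ccc1OCc1ccccc1 | intermediate
12 | [4-(benzyloxy)-3-methoxyphenyl]magnesium bromide | COc1cc([Mg]Br)ccc1OCc1ccccc1 | intermediate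
13 | methyl (2R)-3-[4-(benzyloxy)-3-methoxyphenyl]-2-hydroxypropanoate | COC(=O)[C@H](O)Cc1ccc(OCc2ccccc2)c(OC)c1 | intermediate
14 | methyl (2R)-3-[4-(benzyloxy)-3-methoxyphenyl]-2-(methoxymethoxy)propanoate | COC(=O)[C@H](OCOC)Cc1ccc(OCc2ccccc2)c(OC)c1 | intermediate
15 | methyl (2R)-3-[4-(benzyloxy)-2-bromo-5-methoxyphenyl]-2-(methoxymethoxy)propanoate | COC(=O)[C@H](OCOC)Cc1cc(OC)c(OCc2ccccc2)cc1Br | intermediate
16 | methyl (2E)-3-{5-(benzyloxy)-4-methoxy-2-[(2R)-3-methoxy-2-(methoxymethoxy)-3-oxopropyl]phenyl}prop-2-enoate | COC(=O)/C=C/c1cc(OCc2ccccc2)c(OC)cc1C[C@@H](OCOC)C(=O)OC | intermediate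
17 | methyl (3S)-3-[2',6-bis(benzyloxy)-5'-(1,3-dioxolan-2-yl)-3',5-dimethoxy-[1,1'-biphenyl]-3-yl]-3-{5-(benzyloxy)-4-methoxy-2-[(2R)-3-methoxy-2-(methoxymethoxy)-3-oxopropyl]phenyl}propanoate | COc1cc(C2OCCO2)cc(-c2cc([C@H](CC(=O)OC)c3cc(OCc4ccccc4)c(OC)cc3C[C@@H](OCOC)C(=O)OC)cc(OC)c2OCc2ccccc2)c1OCc1ccccc1 | intermediate
18 | dilithium bis-enolate of 17 (both ester groups as lithium enolates, C1 S) | COc1cc(C2OCCO2)cc(-c2cc([C@H](C=C(OC)O[Li])c3cc(OCc4ccccc4)c(OC)cc3CC(OCOC)=C(OC)O[Li])cc(OC)c2OCc2ccccc2)c1OCc1ccccc1 | intermediate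
19 | dimethyl (1S,2R,3S)-7-(benzyloxy)-1-[2',6-bis(benzyloxy)-5'-(1,3-dioxolan-2-yl)-3',5-dimethoxy-[1,1'-biphenyl]-3-yl]-6-methoxy-3-(methoxymethoxy)-1,2,3,4-tetrahydronaphthalene-2,3-dicarboxylate | COc1cc(C2OCCO2)cc(-c2cc([C@H]3c4cc(OCc5ccccc5)c(OC)cc4C[C@@](OCOC)(C(=O)OC)[C@@H]3C(=O)OC)cc(OC)c2OCc2ccccc2)c1OCc1ccccc1 | intermediate
20 | dimethyl (1S,2R,3S)-7-(benzyloxy)-1-[2',6-bis(benzyloxy)-5'-formyl-3',5-dimethoxy-[1,1'-biphenyl]-3-yl]-3-hydroxy-6-methoxy-1,2,3,4-tetrahydronaphthalene-2,3-dicarboxylate | COc1cc(C=O)cc(-c2cc([C@H]3c4cc(OCc5ccccc5)c(OC)cc4C[C@@](O)(C(=O)OC)[C@@H]3C(=O)OC)cc(OC)c2OCc2ccccc2)c1OCc1ccccc1 | intermediate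
21 | (S)-malic acid | OC(=O)C[C@H](O)C(=O)O | starting material
22 | [(2S,4S)-2-tert-butyl-5-oxo-1,3-dioxolan-4-yl]acetic acid | CC(C)(C)[C@@H]1OC(=O)[C@H](CC(=O)O)O1 | intermediate
23 | [3-(benzyloxy)-4-methoxyphenyl]methanol | COc1ccc(CO)cc1OCc1ccccc1 | starting material
24 | 2-(benzyloxy)-4-(bromomethyl)-1-methoxybenzene | COc1ccc(CBr)cc1OCc1ccccc1 | intermediate
25 | dilithium salt of 22 (lithium carboxylate and lithium dioxolanone enolate, acetal carbon S) | CC(C)(C)[C@@H]1OC(O[Li])=C(CC(=O)O[Li])O1 | intermediate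
26 | {(2S,4S)-4-[3-(benzyloxy)-4-methoxybenzyl]-2-tert-butyl-5-oxo-1,3-dioxolan-4-yl}acetic acid | CC(C)(C)[C@@H]1OC(=O)[C@@](CC(=O)O)(Cc2ccc(OC)c(OCc3ccccc3)c2)O1 | intermediate
27 | mixed anhydride of 26 with pivalic acid | CC(C)(C)[C@@H]1OC(=O)[C@@](CC(=O)OC(=O)C(C)(C)C)(Cc2ccc(OC)c(OCc3ccccc3)c2)O1 | intermediate
28 | (4S)-4-benzyl-3-({(2S,4S)-4-[3-(benzyloxy)-4-methoxybenzyl]-2-tert-butyl-5-oxo-1,3-dioxolan-4-yl}acetyl)-1,3-oxazolidin-2-one | CC(C)(C)[C@@H]1OC(=O)[C@@](CC(=O)N2C(=O)OC[C@@H]2Cc2ccccc2)(Cc2ccc(OC)c(OCc3ccccc3)c2)O1 | intermediate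
29 | Z-dibutylboron enolate of 28 | CCCCB(CCCC)O/C(N1C(=O)OC[C@@H]1Cc1ccccc1)=C\[C@]1(Cc2ccc(OC)c(OCc3ccccc3)c2)O[C@H](C(C)(C)C)OC1=O | intermediate
30 | dimethyl (1S,2R,3S)-1-{5'-[(1S,2R)-3-[(4S)-4-benzyl-2-oxo-1,3-oxazolidin-3-yl]-2-{(2S,4S)-4-[3-(benzyloxy)-4-methoxybenzyl]-2-tert-butyl-5-oxo-1,3-dioxolan-4-yl}-1-hydroxy-3-oxopropyl]-2',6-bis(benzyloxy)-3',5-dimethoxy-[1,1'-biphenyl]-3-yl}-7-(benzyloxy)-3-hydroxy-6-methoxy-1,2,3,4-tetrahydronaphthalene-2,3-dicarboxylate | COc1cc([C@@H](O)[C@@H](C(=O)N2C(=O)OC[C@@H]2Cc2ccccc2)[C@]2(Cc3ccc(OC)c(OCc4ccccc4)c3)O[C@H](C(C)(C)C)OC2=O)cc(-c2cc([C@H]3c4cc(OCc5ccccc5)c(OC)cc4C[C@@](O)(C(=O)OC)[C@@H]3C(=O)OC)cc(OC)c2OCc2ccccc2)c1OCc1ccccc1 | intermediate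
31 | (1S,2S,3S)-7-(benzyloxy)-1-{2',6-bis(benzyloxy)-5'-[(1S,2R,3S)-3-[3-(benzyloxy)-4-methoxybenzyl]-1,3,4-trihydroxy-2-(hydroxymethyl)butyl]-3',5-dimethoxy-[1,1'-biphenyl]-3-yl}-2,3-bis(hydroxymethyl)-6-methoxy-1,2,3,4-tetrahydronaphthalen-3-ol | COc1ccc(C[C@@](O)(CO)[C@H](CO)[C@H](O)c2cc(OC)c(OCc3ccccc3)c(-c3cc([C@H]4c5cc(OCc6ccccc6)c(OC)cc5C[C@@](O)(CO)[C@@H]4CO)cc(OC)c3OCc3ccccc3)c2)cc1OCc1ccccc1 | intermediate
32 | (1S,2S,3S)-7-(benzyloxy)-1-{2',6-bis(benzyloxy)-5'-[(2S,3R,4S)-4-[3-(benzyloxy)-4-methoxybenzyl]-4-hydroxy-3-(hydroxymethyl)oxolan-2-yl]-3',5-dimethoxy-[1,1'-biphenyl]-3-yl}-2,3-bis(hydroxymethyl)-6-methoxy-1,2,3,4-tetrahydronaphthalen-3-ol | COc1ccc(C[C@@]2(O)CO[C@H](c3cc(OC)c(OCc4ccccc4)c(-c4cc([C@H]5c6cc(OCc7ccccc7)c(OC)cc6C[C@@](O)(CO)[C@@H]5CO)cc(OC)c4OCc4ccccc4)c3)[C@H]2CO)cc1OCc1ccccc1 | intermediate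
33 | CNP0252244.1, (1S,2S,3S)-1-{2',6-dihydroxy-5'-[(2S,3R,4S)-4-hydroxy-4-(3-hydroxy-4-methoxybenzyl)-3-(hydroxymethyl)oxolan-2-yl]-3',5-dimethoxy-[1,1'-biphenyl]-3-yl}-2,3-bis(hydroxymethyl)-6-methoxy-1,2,3,4-tetrahydronaphthalene-3,7-diol | COc1ccc(C[C@@]2(O)CO[C@H](c3cc(OC)c(O)c(-c4cc([C@H]5c6cc(O)c(OC)cc6C[C@@](O)(CO)[C@@H]5CO)cc(OC)c4O)c3)[C@H]2CO)cc1O | target

**Count**

Total: 23 steps. Longest linear sequence: 12 steps (1, 2, 3, 6, 7, 13, 14, 15, 20, 21, 22, 23; the arm through steps 8–12 is equally long).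

**Steps most likely to fail**

1. Step 14 (oxidative ring closure). The two enolate carbons may fail to couple (intermolecular coupling, α-bromination by CuBr2 or simple proton return), or C3 may form on the wrong face. The fallback closes the tetralin at C1–C8a by a Friedel–Crafts alkylation instead; it sets out from 8 and 22 and comes back at 20.
 - Commercial [4-(benzyloxy)-3-methoxyphenyl]methanol and PBr3 give 1-(benzyloxy)-4-(bromomethyl)-2-methoxybenzene F1.
 - Alkylation of the dianion of 22 with it, as in step 18, gives {(2S,4S)-4-[4-(benzyloxy)-3-methoxybenzyl]-2-tert-butyl-5-oxo-1,3-dioxolan-4-yl}acetic acid F2, which is converted as in step 19 into its (4S)-4-benzyl-oxazolidinone imide F3.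
 - Bromine–lithium exchange on 8 and quenching with DMF gives 2',6-bis(benzyloxy)-5'-(1,3-dioxolan-2-yl)-3',5-dimethoxy-[1,1'-biphenyl]-3-carbaldehyde F4.
 - Evans syn-aldol addition of the dibutylboron enolate of F3 to F4 gives the β-hydroxy imide F5, with C2 set by the auxiliary and C3 by malic acid.
 - BF3·OEt2 in CH2Cl2 at low temperature, then aqueous acid, ionises the benzylic alcohol. Friedel–Crafts attack of the 4-benzyloxy-3-methoxybenzyl ring, para to its methoxy group, closes the ring with the C1 aryl group trans to the C2 acyl group, the usual outcome of hydroxybenzyl-lactone to aryltetralin cyclisations. The acetal is lost in the work-up, giving the spiro-dioxolanone imide aldehyde F6.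
 - NaOMe in MeOH cleaves the imide and the dioxolanone to the two methyl esters and the free C3 hydroxyl, which is 20.

2. Step 20 (aldol union). The boron enolate of 28 may expel the dioxolanone oxygen by β-elimination, or may add too slowly because its α-carbon is flanked by a fully substituted centre. The fallback uses a nucleophile in which C5′ is already an alcohol protected as an acetonide; it sets out from 26 and comes back at 32.
 - LiAlH4 reduces 26 to (2S)-2-[3-(benzyloxy)-4-methoxybenzyl]butane-1,2,4-triol F7.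
 - 2,2-Dimethoxypropane and PPTS close the five-membered acetonide on the 1,2-diol, giving 2-{(4S)-4-[3-(benzyloxy)-4-methoxybenzyl]-2,2-dimethyl-1,3-dioxolan-4-yl}ethan-1-ol F8.
 - TEMPO (cat.) and PhI(OAc)2 in aqueous MeCN oxidise the primary alcohol to {(4S)-4-[3-(benzyloxy)-4-methoxybenzyl]-2,2-dimethyl-1,3-dioxolan-4-yl}acetic acid F9, which is converted as in step 19 into the (4S)-4-benzyl-oxazolidinone imide F10.
 - Its boron enolate carries only an ordinary ketal oxygen in the β-position; Evans syn-aldol addition to 20 gives the adduct F11.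
 - LiBH4 reduces the imide and both methyl esters to the acetonide-protected polyol F12.
 - CSA in wet CH2Cl2 removes the acetonide and closes the oxolane in the same operation, giving 32.

3. Step 22 (ether closure). The benzylic cation may be intercepted by the electron-rich 3-benzyloxy-4-methoxybenzyl ring (Friedel–Crafts closure to a second aryltetralin) or may fragment before the C5′ hydroxyl captures it. The fallback inverts the last two operations; it sets out from 31 and comes back at 33.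
 - Hydrogenolysis of 31 (H2, Pd/C) gives the fully debenzylated open-chain polyol F13.
 - Its para-hydroxybenzylic alcohol ionises under buffered, nearly neutral aqueous conditions (warm aqueous MeCN, pH about 5) to a para-quinone methide, a much milder electrophile than the cation. Intramolecular addition of the C5′ hydroxyl, the known mode of oxolane formation in phenolic lignans, should close the ring trans to C3′ and give 33.

**Further compounds**

F1 | step 14 | 1-(benzyloxy)-4-(bromomethyl)-2-methoxybenzene | COc1cc(CBr)ccc1OCc1ccccc1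
F2 | step 14 | {(2S,4S)-4-[4-(benzyloxy)-3-methoxybenzyl]-2-tert-butyl-5-oxo-1,3-dioxolan-4-yl}acetic acid | CC(C)(C)[C@@H]1OC(=O)[C@@](CC(=O)O)(Cc2ccc(OCc3ccccc3)c(OC)c2)O1
F3 | step 14 | (4S)-4-benzyl-3-({(2S,4S)-4-[4-(benzyloxy)-3-methoxybenzyl]-2-tert-butyl-5-oxo-1,3-dioxolan-4-yl}acetyl)-1,3-oxazolidin-2-one | CC(C)(C)[C@@H]1OC(=O)[C@@](CC(=O)N2C(=O)OC[C@@H]2Cc2ccccc2)(Cc2ccc(OCc3ccccc3)c(OC)c2)O1
F4 | step 14 | 2',6-bis(benzyloxy)-5'-(1,3-dioxolan-2-yl)-3',5-dimethoxy-[1,1'-biphenyl]-3-carbaldehyde | COc1cc(C2OCCO2)cc(-c2cc(C=O)cc(OC)c2OCc2ccccc2)c1OCc1ccccc1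
F5 | step 14 | syn-aldol adduct of F3 and F4: (4S)-4-benzyl-3-[(2R,3S)-3-hydroxy-3-(biaryl)-2-(dioxolanonyl)propanoyl]oxazolidin-2-one, with the biaryl of F4 and the dioxolanone of F2 | COc1cc(C2OCCO2)cc(-c2cc([C@@H](O)[C@@H](C(=O)N3C(=O)OC[C@@H]3Cc3ccccc3)[C@]3(Cc4ccc(OCc5ccccc5)c(OC)c4)O[C@H](C(C)(C)C)OC3=O)cc(OC)c2OCc2ccccc2)c1OCc1ccccc1
F6 | step 14 | aryltetralin with C3 spiro-fused (2S)-2-tert-butyl-1,3-dioxolan-4-one, C2 (R) [(4S)-4-benzyl-2-oxo-oxazolidin-3-yl]carbonyl, 7-benzyloxy, 6-methoxy and C1 (S) 2',6-bis(benzyloxy)-5'-formyl-3',5-dimethoxybiphenyl-3-yl | COc1cc(C=O)cc(-c2cc([C@H]3c4cc(OCc5ccccc5)c(OC)cc4C[C@]4(O[C@H](C(C)(C)C)OC4=O)[C@@H]3C(=O)N3C(=O)OC[C@@H]3Cc3ccccc3)cc(OC)c2OCc2ccccc2)c1OCc1ccccc1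
F7 | step 20 | (2S)-2-[3-(benzyloxy)-4-methoxybenzyl]butane-1,2,4-triol | COc1ccc(C[C@@](O)(CO)CCO)cc1OCc1ccccc1
F8 | step 20 | 2-{(4S)-4-[3-(benzyloxy)-4-methoxybenzyl]-2,2-dimethyl-1,3-dioxolan-4-yl}ethan-1-ol | COc1ccc(C[C@]2(CCO)COC(C)(C)O2)cc1OCc1ccccc1
F9 | step 20 | {(4S)-4-[3-(benzyloxy)-4-methoxybenzyl]-2,2-dimethyl-1,3-dioxolan-4-yl}acetic acid | COc1ccc(C[C@]2(CC(=O)O)COC(C)(C)O2)cc1OCc1ccccc1
F10 | step 20 | (4S)-4-benzyl-3-({(4S)-4-[3-(benzyloxy)-4-methoxybenzyl]-2,2-dimethyl-1,3-dioxolan-4-yl}acetyl)-1,3-oxazolidin-2-one | COc1ccc(C[C@]2(CC(=O)N3C(=O)OC[C@@H]3Cc3ccccc3)COC(C)(C)O2)cc1OCc1ccccc1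
F11 | step 20 | syn-aldol adduct of F10 and 20: as 30 but with the (4S)-2,2-dimethyl-1,3-dioxolane in place of the dioxolanone | COc1cc([C@@H](O)[C@@H](C(=O)N2C(=O)OC[C@@H]2Cc2ccccc2)[C@@]2(Cc3ccc(OC)c(OCc4ccccc4)c3)COC(C)(C)O2)cc(-c2cc([C@H]3c4cc(OCc5ccccc5)c(OC)cc4C[C@@](O)(C(=O)OC)[C@@H]3C(=O)OC)cc(OC)c2OCc2ccccc2)c1OCc1ccccc1
F12 | step 20 | acetonide of 31 across the C4′ and C5′ hydroxyls | COc1ccc(C[C@]2([C@H](CO)[C@H](O)c3cc(OC)c(OCc4ccccc4)c(-c4cc([C@H]5c6cc(OCc7ccccc7)c(OC)cc6C[C@@](O)(CO)[C@@H]5CO)cc(OC)c4OCc4ccccc4)c3)COC(C)(C)O2)cc1OCc1ccccc1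
F13 | step 22 | fully debenzylated 31 (four free phenols, open-chain tetraol side chain) | COc1ccc(C[C@@](O)(CO)[C@H](CO)[C@H](O)c2cc(OC)c(O)c(-c3cc([C@H]4c5cc(O)c(OC)cc5C[C@@](O)(CO)[C@@H]4CO)cc(OC)c3O)c2)cc1O
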